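**Retrosynthetic overview**
1. Target 9 ← global O‑demethylation of the bis(methyl ether) diarylmethane 7.
2. Ar–CH2 bond of 7 ← transition‑metal‑free reductive coupling of tosylhydrazone 3 with arylboronic acid 4 (key step). It replaces the usual Friedel–Crafts benzylation or bromination of bisphenol F, and with no Pd/Ni all three C–Br bonds are carried through untouched.
3. Hydrazone 3 ← aldehyde 2 ← commercial 3,5‑dibromo‑4‑hydroxybenzaldehyde 1; boronic acid 4 is commercial.
4. No ring is formed: both benzene rings are bought with their bromines already in place.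

Assumption: the target has no stereocentre or other stereo‑element (it is achiral), so "single enantiomer" needs no stereocontrol; only skeleton‑bearing compounds are numbered, other reagents are given with SMILES on the reagent line.

**Step 1**
Reactants: 1 3,5‑dibromo‑4‑hydroxybenzaldehyde
Product: 2 3,5‑dibromo‑4‑methoxybenzaldehyde
Conditions: MeI (1.5 equiv), K2CO3 (2 equiv), DMF, 40 °C, 12 h
Reagents that add atoms: iodomethane, CI
Why: Williamson O‑methylation (SN2): the acidic 2,6‑dibromophenol is fully deprotonated by K2CO3 and the phenoxide attacks unhindered MeI, while the non‑enolisable aldehyde and the aryl bromides are inert.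

**Step 2**
Reactants: 2 3,5‑dibromo‑4‑methoxybenzaldehyde
Product: 3 (E)‑N'‑[(3,5‑dibromo‑4‑methoxyphenyl)methylidene]‑4‑methylbenzenesulfonohydrazide
Conditions: TsNHNH2 (1.05 equiv), MeOH, 60 °C → rt, 2 h; filter the precipitate
Reagents that add atoms: p‑toluenesulfonyl hydrazide, Cc1ccc(cc1)S(=O)(=O)NN
Why: Condensation of an aryl aldehyde with a sulfonyl hydrazide (hydrazone formation) gives the crystalline, thermodynamically preferred E‑hydrazone, whose precipitation drives the equilibrium.

**Step 3**
Reactants: 3 (E)‑N'‑[(3,5‑dibromo‑4‑methoxyphenyl)methylidene]‑4‑methylbenzenesulfonohydrazide; 4 (3‑bromo‑4‑methoxyphenyl)boronic acid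
Product: 7 1,3‑dibromo‑5‑[(3‑bromo‑4‑methoxyphenyl)methyl]‑2‑methoxybenzene, via aryldiazomethane 5 (not isolated), via benzylic boronic acid 6 (not isolated)
Conditions: 4 (1.5 equiv), K2CO3 (1.5 equiv), 1,4‑dioxane, 110 °C, N2, 4 h; aqueous work‑up
Reagents that add atoms: none
Why: Barluenga–Valdés metal‑free reductive coupling: Bamford–Stevens loss of sulfinate from 3 gives diazo compound 5, which binds the boron of 4 and undergoes a 1,2‑aryl shift with N2 loss to racemic boronic acid 6, which protodeboronates in situ to the CH2 group (its transient stereocentre is erased), and with no transition metal present the three C–Br bonds do not react.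

**Step 4**
Reactants: 7 1,3‑dibromo‑5‑[(3‑bromo‑4‑methoxyphenyl)methyl]‑2‑methoxybenzene
Product: 9 2,6‑dibromo‑4‑[(3‑bromo‑4‑hydroxyphenyl)methyl]phenol, via bis(dibromoboryl) ether 8 (not isolated)
Conditions: BBr3 (4 equiv, 1 M in CH2Cl2), CH2Cl2, −78 °C → rt, 12 h; then ice/H2O
Reagents that add atoms: none
Why: Lewis‑acid ether cleavage (BBr3 O‑demethylation): boron coordinates each ether oxygen, bromide removes the methyl by SN2 to give aryloxy‑dibromoborane 8, and water hydrolyses the B–O bonds to the free phenols, with aryl bromides and the diarylmethane CH2 stable under these conditions.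

**Compound list**
1 | 3,5‑dibromo‑4‑hydroxybenzaldehyde | O=Cc1cc(Br)c(O)c(Br)c1 | starting material
2 | 3,5‑dibromo‑4‑methoxybenzaldehyde | COc1c(Br)cc(C=O)cc1Br | intermediate
3 | (E)‑N'‑[(3,5‑dibromo‑4‑methoxyphenyl)methylidene]‑4‑methylbenzenesulfonohydrazide | COc1c(Br)cc(/C=N/NS(=O)(=O)c2ccc(C)cc2)cc1Br | intermediate
4 | (3‑bromo‑4‑methoxyphenyl)boronic acid | COc1ccc(B(O)O)cc1Br | starting material
5 | 1,3‑dibromo‑5‑(diazomethyl)‑2‑methoxybenzene | COc1c(Br)cc(C=[N+]=[N-])cc1Br | intermediate
6 | [(3‑bromo‑4‑methoxyphenyl)(3,5‑dibromo‑4‑methoxyphenyl)methyl]boronic acid (racemic) | COc1ccc(C(B(O)O)c2cc(Br)c(OC)c(Br)c2)cc1Br | intermediate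
7 | 1,3‑dibromo‑5‑[(3‑bromo‑4‑methoxyphenyl)methyl]‑2‑methoxybenzene | COc1ccc(Cc2cc(Br)c(OC)c(Br)c2)cc1Br | intermediate
8 | 1,3‑dibromo‑5‑{[3‑bromo‑4‑(dibromoboryloxy)phenyl]methyl}‑2‑(dibromoboryloxy)benzene | BrB(Br)Oc1ccc(Cc2cc(Br)c(OB(Br)Br)c(Br)c2)cc1Br | intermediate
9 | 2,6‑dibromo‑4‑[(3‑bromo‑4‑hydroxyphenyl)methyl]phenol (CNP0244525.0) | Oc1ccc(Cc2cc(Br)c(O)c(Br)c2)cc1Br | target

**Total step count:** 4
**Longest linear sequence:** 4 steps (1 → 2 → 3 → 7 → 9); coupling partner 4 is purchased.

**Three steps most likely to fail**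

Step 3 (key coupling; risks are azine or stilbene formation from diazo compound 5 and protodeboronation of 4). The fallback sets out from compound 2 and comes back at compound 7. Commercial 2‑bromo‑4‑iodoanisole (COc1ccc(I)cc1Br) undergoes selective I/Mg exchange with iPrMgCl·LiCl (THF, −30 °C) to give (3‑bromo‑4‑methoxyphenyl)magnesium chloride F1. This adds to aldehyde 2 (−30 → 0 °C, NH4Cl quench) to give racemic (3‑bromo‑4‑methoxyphenyl)(3,5‑dibromo‑4‑methoxyphenyl)methanol F2. Ionic hydrogenation with Et3SiH/TFA (CH2Cl2, 0 °C → rt) then removes the benzhydrylic hydroxyl through the anisyl‑stabilised cation, erasing the stereocentre and giving 7.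

Step 4 (risks are acid‑induced transbenzylation of the electron‑rich diarylmethane and incomplete cleavage of one ether). The fallback sets out from compound 1 and comes back at compound 9 without any protecting group. Excess NaBH4 (MeOH, 0 °C) reduces 1 to 2,6‑dibromo‑4‑(hydroxymethyl)phenol F3. Catalytic TfOH in HFIP ionises it to the benzyl cation/p‑quinone methide, which alkylates commercial 2‑bromophenol (5 equiv, Oc1ccccc1Br) para to its hydroxyl in a Friedel–Crafts benzylation. This gives 9 directly; the minor ortho isomer and excess 2‑bromophenol are removed by chromatography.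

Step 1 (risk is sluggish alkylation of the hindered, weakly nucleophilic 2,6‑dibromophenoxide). The fallback sets out from compound 1 and comes back at compound 2 by Mitsunobu methylation (MeOH, PPh3, DIAD, THF, 0 °C → rt). Here the acidic phenol is an ideal pronucleophile and the electrophile is the small methoxyphosphonium ion generated under neutral redox conditions, not an alkyl halide. No new compound is made (F0).

**Further compounds**
F1 | step 3 | (3‑bromo‑4‑methoxyphenyl)magnesium chloride | COc1ccc([Mg]Cl)cc1Br
F2 | step 3 | (3‑bromo‑4‑methoxyphenyl)(3,5‑dibromo‑4‑methoxyphenyl)methanol (racemic) | COc1ccc(C(O)c2cc(Br)c(OC)c(Br)c2)cc1Br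
F3 | step 4 | 2,6‑dibromo‑4‑(hydroxymethyl)phenol | OCc1cc(Br)c(O)c(Br)c1
F0 | step 1 | none | none
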